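## Structural features

The target is one benzene ring with three substituents in a 1,3,4-pattern: an (E)-methyl propenoate chain at C1, a 3-methylbut-2-enyl (prenyl) group at C3, and at C4 an oxygen acylated by a (3S)-3-acetoxybutanoyl chain. There are no other rings. The side chains are attached through one aryl–vinyl C–C bond at C1, one aryl–CH2 bond at C3 and one aryl ester C–O bond at C4. The only stereocentre is C3 of the butanoyl chain; it carries the acetate, lies β to the aryl ester carbonyl and has no stereogenic neighbour, so the task is supply and preservation of configuration, not relative control. The fragile groups are the aryl ester (an activated ester, easily cleaved by nucleophiles and bases), the β-acetoxy group (a leaving group for E1cB elimination) and the prenyl alkene next to the phenolic oxygen (acid closes it to a 2,2-dimethylchroman once the phenol is free). Three different esters (methyl, acetate, aryl) must also stay distinct. The real difficulty is placing exactly one prenyl group on the ring carbon ortho to the oxygen, where classical phenol prenylation has to contend with O- versus C-alkylation, ortho versus para attack and double alkylation. The second difficulty is attaching the acyl chain late without eliminating acetate. The key step uses the fact that the prenyl CH2 sits on C3, directly beside the oxygen-bearing C4. C4–O and C3–CH2 form a salicyl unit, so this CH2 can be the exocyclic methylene of an ortho-quinone methide (C4=O, C3=CH2), and a 2-methylprop-1-enyl nucleophile adding there creates the CH2–CH= bond of the prenyl group.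

## Logic of the disconnections

**12 to 9 and 11.** The acyl–oxygen bond of the aryl ester at C4 is cut. It is the most labile bond in the molecule and the natural point of convergence. The cut removes the stereocentre and the elimination-prone β-acetoxy ester from the aromatic half, leaving an achiral phenol and a four-carbon acid. The forward step must acylate an ortho-substituted phenol under conditions mild enough to avoid loss of acetate. Because this ester would survive neither an organomagnesium reagent nor hot amine base, it has to be the last step.

**11 to 10.** The acetate O–acyl bond is cut, which takes the chiral fragment back to a chiral-pool hydroxy acid that already has the (S) configuration. The forward step must acylate the hydroxyl only, break no bond at the stereocentre and return the carboxyl group free.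

**9 to 7 and 8.** The bond between ring carbon C1 and the β-carbon of the propenoate is cut. 8 supplies all three carbons and the methyl ester at once, and the mechanism of the coupling sets the E geometry. The aromatic fragment is reduced to a bromophenol whose bromine is a spectator in the key step. The forward step needs a palladium catalyst that inserts into an electron-rich C–Br bond in the presence of a free phenol without engaging the prenyl alkene. Carrying the acrylate through the key step instead would expose an enoate to excess 4, so the bromine is kept until after it.

**7 to 3 and 4 (key disconnection).** The CH2–CH= bond of the prenyl group is cut, between the benzylic carbon and the alkenyl carbon. This turns a regioselective aromatic prenylation into a conjugate addition whose site is fixed in advance, because the benzylic carbon is already present as the hydroxymethyl carbon of 3. The forward step passes through 5 and 6. It requires two equivalents of 4, generation of 6 at low temperature with 4 always in excess, and a halogen that resists halogen–magnesium exchange. Bromine is chosen over iodine for that reason.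

**3 to 2 to 1.** A benzylic C–H bond (reduction) and the phenolic O–carbonate bond are cut. 1 already carries the oxygen, the ortho carbon and the para bromine in the right positions, so no aromatic substitution is needed anywhere in the route. The carbonate must be installed before the reduction, and the reduction must not generate a free alkoxide, or the trigger fires early. This calls for a neutral, electrophilic hydride donor.

## Other disconnections considered

**Alternative 1:** The cut goes through the arene itself, at ring bonds C1–C2 and C5–C6 (C1 bears the acrylate, C3 the prenyl group, C4 the oxygen). C2 to C5 would come from the silyl dienol ether A1, 2-[tert-butyl(dimethyl)silyl]oxy-3-(3-methylbut-2-enyl)buta-1,3-diene, and C1, C6 and a formyl carbon from prop-2-ynal A2.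

- Forward key step: a [4+2] cycloaddition of A1 and A2 would close the carbocycle as the cyclohexa-1,4-diene A3. In A3 the silyloxy carbon is C4 and the prenyl carbon is C5; the prenyl locant becomes 3 only after aromatisation and renumbering. Dehydrogenation would give the benzaldehyde A4, and a two-carbon olefination plus desilylation would lead to 9.
- In favour: the prenyl group is in place before the ring exists, so no aromatic substitution selectivity arises. The reaction is concerted and needs no excess organometallic reagent. The aldehyde of A4 allows a palladium-free olefination.
- Against: it builds a benzene ring that can be bought with the correct substitution pattern. A1 needs its own multi-step preparation and is acid-sensitive. A2 is volatile, lachrymatory and prone to violent polymerisation. The orientation relies on the siloxy group outweighing the opposing alkyl group on the neighbouring diene carbon. The aromatisation must spare the prenyl alkene and its doubly activated CH2.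
- Comparison: on positional control of the prenyl group the two plans are equal, since both fix it by construction. On avoiding transition-metal catalysis and cryogenic organometallic chemistry this alternative is the better. On step economy (roughly nine or ten steps against six), reagent safety and risk of isomer formation the chosen plan is better.

**Alternative 2:** The cut is in the side chain, at the CH2–CH(O) bond of the butanoyl unit, so the stereocentre is created on the intact aryl ester.

- Forward key step: the aryl acetate A5 (the acetate of 9) would be converted into its trimethylsilyl ketene acetal A6. A6 would add to the Re face of acetaldehyde A7 under Ti(OiPr)4 with a BINOL-derived ligand, a Mukaiyama aldol through an open transition state, to give the (S)-carbinol A8. Acetylation of A8 would give 12.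
- In favour: the configuration is set by a catalyst, so either enantiomer is reachable by choice of ligand and no chiral building block is needed. No β-acyloxy acid has to be activated, so elimination at the coupling stage cannot occur.
- Against: it does not address the prenyl problem and still needs 9. Enolates of aryl acetates fragment readily, so the silylation has to outrun that. The amide base has a competing electrophile in the cinnamate. A7 is small, volatile and self-condensing, and methyl versus hydrogen is the hardest case for facial discrimination. The enantiomeric purity would have to be established, whereas 10 brings it.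
- Comparison: on flexibility of absolute configuration this alternative is the better. On mildness of the final acetylation it is equal. On step economy (four operations from 9 against two for steps 5 and 6) and on stereochemical security the chosen plan is better. The chosen plan has no stereo-forming event at all.

**Alternative 3:** The cut is the aryl–CH2 bond between ring carbon C3 and C1 of the prenyl group.

- Forward key step: a membrane-bound UbiA-type prenyltransferase with MgCl2 as cofactor would transfer the dimethylallyl unit of dimethylallyl diphosphate A10 to C3 of p-coumaric acid A9. This is an electrophilic aromatic substitution inside the active site and would give drupanin A11. Selective methyl esterification of the carboxyl group of A11 would give 9, after which the endgame is the same.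
- In favour: one step assembles the whole prenylated cinnamate skeleton from a cheap biogenic acid with the E-alkene already present. The active site sets the position. No protecting groups, palladium or organometallic reagents are needed.
- Against: the enzyme is membrane-bound and needs microsomes or an engineered host. A10 is costly and labile unless regenerated in situ. A second prenylation at C5 is the natural follow-up reaction. Preparative throughput and product isolation from such systems are uncertain.
- Comparison: on step economy (about four steps against six) and atom economy this alternative is the better. On regiocontrol the plans are equal, by active site in one and by the salicyl skeleton in the other. The polarity is reversed: an electrophilic prenyl unit attacks the ring here, whereas the chosen plan adds a nucleophilic alkenyl unit to an electrophilic benzylic carbon. On accessibility with ordinary laboratory equipment and on scalability the chosen plan is better.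

Key step: step 3

Remark on the chemistry: 4 is used as its commercial solution in THF and 10 as the commercial free acid of high enantiomeric purity; acetylation and esterification leave the priority order at the stereocentre unchanged, so (S) in 10 corresponds to (S) in 12.

## Route

Step 1
Reactants: 1 5-bromosalicylaldehyde (5-bromo-2-hydroxybenzaldehyde)
Product: 2 tert-butyl (4-bromo-2-formylphenyl) carbonate
Conditions: Boc2O, i-Pr2NEt, DMAP (cat.), CH2Cl2, 0 °C → rt
Reagents that add atoms: di-tert-butyl dicarbonate, CC(C)(C)OC(=O)OC(=O)OC(C)(C)C
Why: DMAP-catalysed tert-butoxycarbonylation of the phenol (nucleophilic acyl substitution); the aldehyde and the aryl bromide are inert, and the carbonate later serves as the trigger for the key step.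

Step 2
Reactants: 2 tert-butyl (4-bromo-2-formylphenyl) carbonate
Product: 3 tert-butyl [4-bromo-2-(hydroxymethyl)phenyl] carbonate
Conditions: BH3·SMe2, THF, 0 °C; then H2O, 0 °C
Reagents that add atoms: none
Why: Borane reduction of the aldehyde; borane is an electrophilic hydride donor that leaves the oxygen bound to boron and never produces a free alkoxide, so the carbonate does not migrate, and the aryl carbonate and aryl bromide are not reduced at 0 °C; neutral hydrolysis frees the benzylic alcohol.

Step 3
Reactants: 3 tert-butyl [4-bromo-2-(hydroxymethyl)phenyl] carbonate; 4 2-methylprop-1-enylmagnesium bromide
Product: 7 4-bromo-2-(3-methylbut-2-enyl)phenol, via benzylic carbonate magnesium phenoxide 5 (not isolated), via ortho-quinone methide 6 (not isolated)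
Conditions: 4 (3 equiv), THF, −78 °C → rt; then aq. NH4Cl
Reagents that add atoms: none
Why: The first equivalent of 4 deprotonates the benzylic hydroxyl of 3, and the magnesium alkoxide attacks the neighbouring aryl carbonate through a six-membered cyclic tetrahedral intermediate, moving the tert-butoxycarbonyl group from the phenolic to the benzylic oxygen to give phenoxide 5. Phenoxide 5 expels tert-butyl carbonate in a 1,4-elimination to give ortho-quinone methide 6, whose exocyclic methylene is a strong acceptor because addition restores the aromatic sextet. A second equivalent of 4 adds through its sp2 carbon to that methylene (1,4-addition), forming the CH2–CH= bond of the prenyl group and the magnesium salt of 7. The closest known reaction type is the base-triggered carbonate migration and elimination route to ortho-quinone methides with in situ capture by organomagnesium reagents, applied here with an alkenyl nucleophile. No ring is closed and no stereocentre is formed; the alkene of 4 is carried over unchanged and has no E/Z question because its far carbon bears two methyl groups. The selectivity needed is 1,4-addition ahead of self-cycloaddition of 6 and ahead of attack of 4 on the carbonate carbonyl; the acid–base step is far faster than carbonyl addition, and 6 is released gradually below 0 °C into a solution that always contains excess 4. The site of prenylation is fixed by the salicyl skeleton of 3, so C- versus O-alkylation, ortho versus para attack and double prenylation cannot arise, and the aryl bromide is inert because alkenylmagnesium halides do not undergo bromine–magnesium exchange at these temperatures.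

Step 4
Reactants: 7 4-bromo-2-(3-methylbut-2-enyl)phenol; 8 methyl acrylate
Product: 9 methyl (E)-3-[4-hydroxy-3-(3-methylbut-2-enyl)phenyl]prop-2-enoate
Conditions: 8 (3 equiv), Pd(OAc)2 (cat.), P(o-tol)3, Et3N, DMF, 100 °C
Reagents that add atoms: none
Why: Mizoroki–Heck reaction: zerovalent palladium formed in situ inserts into the C–Br bond, and syn-insertion of 8 followed by syn-β-hydride elimination gives the E-cinnamate; the aryl–palladium centre is meta to the prenyl chain and cannot cyclise onto it, the trisubstituted prenyl alkene is far less reactive than the acrylate, and free para-bromophenols are established substrates with this hindered phosphine.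

Step 5
Reactants: 10 (S)-3-hydroxybutanoic acid
Product: 11 (S)-3-acetoxybutanoic acid
Conditions: Ac2O, pyridine, DMAP (cat.), 0 °C → rt; then H2O, dilute HCl work-up
Reagents that add atoms: acetic anhydride, CC(=O)OC(C)=O
Why: O-Acetylation of the secondary alcohol by nucleophilic acyl substitution at the anhydride; no bond to C3 is made or broken, so the (S) configuration is retained, and the aqueous work-up returns the carboxyl group as the free acid.

Step 6
Reactants: 9 methyl (E)-3-[4-hydroxy-3-(3-methylbut-2-enyl)phenyl]prop-2-enoate; 11 (S)-3-acetoxybutanoic acid
Product: 12 methyl (E)-3-[4-[(3S)-3-acetyloxybutanoyl]oxy-3-(3-methylbut-2-enyl)phenyl]prop-2-enoate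
Conditions: EDC·HCl, DMAP (cat.), CH2Cl2, 0 °C → rt
Reagents that add atoms: none
Why: Steglich esterification (carbodiimide activation of the acid with DMAP as acyl-transfer catalyst) acylates the phenol under nearly neutral conditions; the stereocentre is β to the carbonyl and is not involved, and low temperature with only catalytic DMAP limits E1cB loss of acetate.

## Compound list

1 | 5-bromosalicylaldehyde (5-bromo-2-hydroxybenzaldehyde) | O=Cc1cc(Br)ccc1O | starting material
2 | tert-butyl (4-bromo-2-formylphenyl) carbonate | CC(C)(C)OC(=O)Oc1ccc(Br)cc1C=O | intermediate
3 | tert-butyl [4-bromo-2-(hydroxymethyl)phenyl] carbonate | CC(C)(C)OC(=O)Oc1ccc(Br)cc1CO | intermediate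
4 | 2-methylprop-1-enylmagnesium bromide | CC(C)=C[Mg]Br | starting material
5 | bromomagnesium 4-bromo-2-[(tert-butoxycarbonyloxy)methyl]phenolate | CC(C)(C)OC(=O)OCc1cc(Br)ccc1O[Mg]Br | intermediate (not isolated)
6 | 4-bromo-6-methylidenecyclohexa-2,4-dien-1-one | C=C1C=C(Br)C=CC1=O | intermediate (not isolated)
7 | 4-bromo-2-(3-methylbut-2-enyl)phenol | CC(C)=CCc1cc(Br)ccc1O | intermediate
8 | methyl acrylate | C=CC(=O)OC | starting material
9 | methyl (E)-3-[4-hydroxy-3-(3-methylbut-2-enyl)phenyl]prop-2-enoate | COC(=O)/C=C/c1ccc(O)c(CC=C(C)C)c1 | intermediate
10 | (S)-3-hydroxybutanoic acid | C[C@H](O)CC(=O)O | starting material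
11 | (S)-3-acetoxybutanoic acid | C[C@H](OC(C)=O)CC(=O)O | intermediate
12 | methyl (E)-3-[4-[(3S)-3-acetyloxybutanoyl]oxy-3-(3-methylbut-2-enyl)phenyl]prop-2-enoate | COC(=O)/C=C/c1ccc(OC(=O)C[C@H](C)OC(C)=O)c(CC=C(C)C)c1 | target

## Step count and least certain steps

Total steps: 6. Longest linear sequence: 5 (steps 1, 2, 3, 4 and 6); step 5 is a one-step side branch.

**Step 3 (key step).** The most likely failure is self-cycloaddition and oligomerisation of the ortho-quinone methide when it is generated faster than it is trapped. Attack of the organomagnesium reagent on the carbonate carbonyl would strip the trigger and leave an unreactive salicyl alcohol salt. Partial bromine–magnesium exchange could occur on warming. The fallback sets out from 1 and returns at 7. It makes the same CH2–CH= bond by a copper-catalysed substitution instead of a conjugate addition. 1 is protected with MOMCl and i-Pr2NEt as 5-bromo-2-(methoxymethoxy)benzaldehyde F1. F1 is reduced with NaBH4 in MeOH to [5-bromo-2-(methoxymethoxy)phenyl]methanol F2. Appel bromination (CBr4, PPh3, CH2Cl2, 0 °C) gives 4-bromo-2-(bromomethyl)-1-(methoxymethoxy)benzene F3. Coupling of F3 with 4 under catalytic Li2CuCl4 in THF at −78 to 0 °C gives 4-bromo-1-(methoxymethoxy)-2-(3-methylbut-2-enyl)benzene F4. Brief treatment with dilute HCl in MeOH at room temperature should remove the acetal and give 7. This costs three extra steps, and the acid step must be kept short so that the prenyl phenol does not close to a chroman.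

**Step 4.** Oxidative addition into the electron-rich bromophenol may be slow, more so once the phenol is partly deprotonated, and palladium metal may precipitate. Palladium hydride species could migrate the prenyl double bond or promote cyclisation of the phenol onto it. Base- or phosphine-promoted oxa-Michael addition of the phenol to 8 is also possible. The fallback sets out from 7 and returns at 9 without palladium. The phenol of 7 is deprotonated with NaH, bromine–lithium exchange is carried out with t-BuLi in THF at −78 °C, and the aryllithium is quenched with DMF to give 4-hydroxy-3-(3-methylbut-2-enyl)benzaldehyde F5. Wittig olefination of F5 with methyl (triphenylphosphoranylidene)acetate in toluene at 80 °C should give 9 with E selectivity from the stabilised ylide.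

**Step 6.** Base-promoted β-elimination of acetate can occur from the activated acyl species, or from the product, whose α-hydrogens are acidified by the aryloxy group. If acyl transfer to the ortho-substituted phenol is slow, rearrangement of the activated acid to an unreactive N-acylurea competes. The fallback sets out from 10, uses 9 and returns at 12; it carries the hydroxyl through the coupling as a silyl ether, which is a poor leaving group. 10 is bis-silylated with TBSCl and imidazole in DMF to tert-butyl(dimethyl)silyl (3S)-3-[tert-butyl(dimethyl)silyl]oxybutanoate F6. The silyl ester is cleaved with K2CO3 in aqueous MeOH to (3S)-3-[tert-butyl(dimethyl)silyl]oxybutanoic acid F7. Coupling of F7 with 9 under EDC·HCl and catalytic DMAP gives methyl (E)-3-[4-[(3S)-3-[tert-butyl(dimethyl)silyl]oxybutanoyl]oxy-3-(3-methylbut-2-enyl)phenyl]prop-2-enoate F8. HF·pyridine in THF at 0 °C should free the carbinol as methyl (E)-3-[4-[(3S)-3-hydroxybutanoyl]oxy-3-(3-methylbut-2-enyl)phenyl]prop-2-enoate F9, which is the same compound as A8. Acetylation of F9 with Ac2O and pyridine at 0 °C gives 12.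

**Step 2.** The carbonate may transfer early from the phenolic to the benzylic oxygen if any basic or alkoxide species is present during reduction, quench or purification. That would be followed by loss of tert-butyl carbonate and oligomerisation, or by over-reduction of the benzylic position. The fallback sets out from 1 and returns at 3 by reversing the order of operations. NaBH4 in MeOH reduces 1 to 4-bromo-2-(hydroxymethyl)phenol F10. The more acidic phenolic hydroxyl of F10 is then carbonylated selectively with one equivalent of Boc2O (i-Pr2NEt, catalytic DMAP, CH2Cl2, 0 °C) to give 3. If part of the carbonate ends up on the benzylic oxygen, the isomer tert-butyl (5-bromo-2-hydroxyphenyl)methyl carbonate F11 is the protonated form of 5 and would enter step 3 at the same intermediate, so the regiochemistry of this protection is forgiving.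

## Further compounds

F1 | step 3 | 5-bromo-2-(methoxymethoxy)benzaldehyde | COCOc1ccc(Br)cc1C=O
F2 | step 3 | [5-bromo-2-(methoxymethoxy)phenyl]methanol | COCOc1ccc(Br)cc1CO
F3 | step 3 | 4-bromo-2-(bromomethyl)-1-(methoxymethoxy)benzene | COCOc1ccc(Br)cc1CBr
F4 | step 3 | 4-bromo-1-(methoxymethoxy)-2-(3-methylbut-2-enyl)benzene | COCOc1ccc(Br)cc1CC=C(C)C
F5 | step 4 | 4-hydroxy-3-(3-methylbut-2-enyl)benzaldehyde | CC(C)=CCc1cc(C=O)ccc1O
F6 | step 6 | tert-butyl(dimethyl)silyl (3S)-3-[tert-butyl(dimethyl)silyl]oxybutanoate | C[C@H](O[Si](C)(C)C(C)(C)C)CC(=O)O[Si](C)(C)C(C)(C)C
F7 | step 6 | (3S)-3-[tert-butyl(dimethyl)silyl]oxybutanoic acid | C[C@H](O[Si](C)(C)C(C)(C)C)CC(=O)O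
F8 | step 6 | methyl (E)-3-[4-[(3S)-3-[tert-butyl(dimethyl)silyl]oxybutanoyl]oxy-3-(3-methylbut-2-enyl)phenyl]prop-2-enoate | COC(=O)/C=C/c1ccc(OC(=O)C[C@H](C)O[Si](C)(C)C(C)(C)C)c(CC=C(C)C)c1
F9 | step 6 | methyl (E)-3-[4-[(3S)-3-hydroxybutanoyl]oxy-3-(3-methylbut-2-enyl)phenyl]prop-2-enoate (identical with A8) | COC(=O)/C=C/c1ccc(OC(=O)C[C@H](C)O)c(CC=C(C)C)c1
F10 | step 2 | 4-bromo-2-(hydroxymethyl)phenol | OCc1cc(Br)ccc1O
F11 | step 2 | tert-butyl (5-bromo-2-hydroxyphenyl)methyl carbonate | CC(C)(C)OC(=O)OCc1cc(Br)ccc1O
A1 | alternative 1 | 2-[tert-butyl(dimethyl)silyl]oxy-3-(3-methylbut-2-enyl)buta-1,3-diene | C=C(O[Si](C)(C)C(C)(C)C)C(=C)CC=C(C)C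
A2 | alternative 1 | prop-2-ynal | C#CC=O
A3 | alternative 1 | 4-[tert-butyl(dimethyl)silyl]oxy-5-(3-methylbut-2-enyl)cyclohexa-1,4-diene-1-carbaldehyde | O=CC1=CCC(O[Si](C)(C)C(C)(C)C)=C(CC=C(C)C)C1
A4 | alternative 1 | 4-[tert-butyl(dimethyl)silyl]oxy-3-(3-methylbut-2-enyl)benzaldehyde | O=Cc1ccc(O[Si](C)(C)C(C)(C)C)c(CC=C(C)C)c1
A5 | alternative 2 | methyl (E)-3-[4-acetyloxy-3-(3-methylbut-2-enyl)phenyl]prop-2-enoate | COC(=O)/C=C/c1ccc(OC(C)=O)c(CC=C(C)C)c1
A6 | alternative 2 | methyl (E)-3-[3-(3-methylbut-2-enyl)-4-(1-trimethylsilyloxyethenoxy)phenyl]prop-2-enoate | COC(=O)/C=C/c1ccc(OC(=C)O[Si](C)(C)C)c(CC=C(C)C)c1
A7 | alternative 2 | acetaldehyde | CC=O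
A8 | alternative 2 | methyl (E)-3-[4-[(3S)-3-hydroxybutanoyl]oxy-3-(3-methylbut-2-enyl)phenyl]prop-2-enoate | COC(=O)/C=C/c1ccc(OC(=O)C[C@H](C)O)c(CC=C(C)C)c1
A9 | alternative 3 | p-coumaric acid, (E)-3-(4-hydroxyphenyl)prop-2-enoic acid | O=C(O)/C=C/c1ccc(O)cc1
A10 | alternative 3 | dimethylallyl diphosphate | CC(C)=CCOP(=O)(O)OP(=O)(O)O
A11 | alternative 3 | drupanin, (E)-3-[4-hydroxy-3-(3-methylbut-2-enyl)phenyl]prop-2-enoic acid | CC(C)=CCc1cc(/C=C/C(=O)O)ccc1O
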